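(The readings come from a simulation for an exercise.)

The constants mean little to me until they are times. Eta's first reading, target 9.8% at 20.0 s, puts the pseudo-first-order lifetime of the electrophile, the time the opening rate would need for the whole charge, at 204 s.

| flask | electrophile | nucleophile | remark | time |
|---|---|---|---|---|
| eta | 0.050 M | 1.5 equiv | run made earlier |  |
| zeta | 0.050 M | 1 equiv | run made earlier |  |
| epsilon | 0.050 M | 2.2 equiv | run made earlier |  |
| alpha | 0.075 M | 1.5 equiv | run made earlier |  |
| maple | 0.050 M | 1.50 equiv (fed, over 80 s) | all else is in the flask from the start; the feed brings no volume worth counting | 2.0 min |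
| birch | 0.050 M | 1.50 equiv (in portions, 2, over 80 s) | first portion at the start, last at 80 s | 2.0 min |
| oak | 0.050 M | 1.50 equiv | everything together at the start | 2.0 min |
| larch | 0.050 M (fed, over 80 s) | 1.50 equiv | all else is in the flask from the start; the feed brings no volume worth counting | 2.0 min |

eta run (percent of the electrophile charged)

| time / s | side product / % | target / % |
|---|---|---|
| 20.0 | 1.9 | 9.8 |
| 40.0 | 4.1 | 17.2 |
| 50.0 | 6.0 | 20.5 |
| 80.0 | 12.5 | 24.0 |

zeta run (percent of the electrophile charged)

| time / min | side product / % | target / % |
|---|---|---|
| 0.667 | 4.3 | 10.6 |
| 1.33 | 8.4 | 16.2 |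
| 2.00 | 15.9 | 19.6 |
| 2.50 | 20.3 | 20.7 |

epsilon run (percent of the electrophile charged)

| time / min | side product / % | target / % |
|---|---|---|
| 0.667 | 6.1 | 23.0 |
| 1.33 | 14.8 | 33.7 |
| 2.00 | 23.1 | 39.0 |
| 2.50 | 28.4 | 41.1 |

alpha run (percent of the electrophile charged)

| time / min | side product / % | target / % |
|---|---|---|
| 0.333 | 1.8 | 13.3 |
| 0.833 | 10.5 | 24.1 |
| 1.50 | 22.5 | 29.5 |
| 2.50 | 35.9 | 30.8 |

(each reading ± 0.5 percentage points)

* the flask that comes out highest in amount of side product, in percent of the electrophile charged; "all alike" if 1.5 percentage points covers them all (maple / birch / oak / larch / all alike)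
* amount of side product at the end, in percent of the electrophile charged, maple
* amount of side product at the end, in percent of the electrophile charged, birch
* amount of side product at the end, in percent of the electrophile charged, oak
* amount of side product at the end, in percent of the electrophile charged, larch

- percent here means electrophile units held: one side product counts as two

Maple looks nearly the same as eta: it has the same charges, but its nucleophile comes in over 80 s. Because that feed is shorter than the lifetime, I treat it as a late start. The mean moment of arrival is 40.0 s, and the shifted clock, reading time minus that moment, stands at 80.0 s when maple is read at 2.0 min. Birch and larch have the same mean moment of arrival, so I take eta's reading at 80.0 s, side product 12.5%, as one rough figure for maple, birch and larch; this figure sets aside how each charge arrives, so I claim no closeness among those flasks.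

Oak is eta's recipe read at the full 2.0 min. Interpolating in equivalents between zeta (15.9%) and epsilon (23.1%) at that time, I get 18.9% for oak. The lost clock matters because, from 40.0 s to 80.0 s, eta's side product grew 3.05-fold and its target 1.40-fold. So I commit to oak as highest, by 6.4 percentage points, which is beyond the margin.

The forecast also names oak, with 19.8% (18.4% to 21.2%) for oak, which is above my figure. Unlike my single figure, it separates the fed flasks: maple 12.3% (10.8% to 13.9%), birch 13.6% (12% to 15.3%) and larch 11.2% (9.7% to 12.9%). Its ground: "Feeding delays target formation".

The flasks give oak as highest: maple 12.6%, birch 13.7%, oak 19.8%, larch 11.6%.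

    acid set free → by-product carried off (k = 0.00336 s⁻¹)
    nucleophile + acid set free ⇌ protonated nucleophile, settled at all times (K = 2450 M⁻¹)
    electrophile + target → side product (k = 0.129 M⁻¹ s⁻¹)
    electrophile + nucleophile → acid set free + target (k = 0.0813 M⁻¹ s⁻¹)

Maple at 80.0 s on the shifted clock ends at 12.6% against eta's 12.5%, and larch at the end of its feed, 40.0 s on that clock, holds side product 3.93% against eta's 4.1% at 40.0 s. In oak, electrophile goes into target 4.2 times as fast as into side product at 0.675 min, and that ratio has fallen to 1.7 at 2.00 min, the end of the 40.0 s of clock that oak has beyond the fed flasks.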